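**Remarks on the chemistry (assumptions)**

- The stereodescriptor in the SMILES is read as 2S (priorities at C2: O1 > C1′ of ring B > C3 > H), the configuration of the natural flavanones.
- The chiral acid of step 12 is taken to be the antipode that delivers 20. The sense of induction of an ion-pair recombination of this kind cannot be derived with confidence from a model, so the antipode is to be fixed by the first experiment.

## Structural features

The target is a (2S)-flavanone: benzene ring A is fused to ring C, a 2,3-dihydro-4H-pyran-4-one made of O1, C2, C3, C4, C4a and C8a, and ring B is attached at C2. Ring A carries a free hydroxyl at C7 and a 3-methylbut-2-enyl (prenyl) chain at C8, wedged between O1 and the C7 hydroxyl; there is no oxygen at C5. Ring B is a 7-hydroxy-2,2-dimethyl-2H-chromen-6-yl unit: it is bound to C2 through C1′, has a free hydroxyl at C2′ ortho to that bond, and carries a 2,2-dimethylpyran ring (ring D) fused linearly across C4′(O)–C5′(C). C2 is the only stereocenter; it is benzylic, bears O1, lies β to the C4 ketone and has no neighbouring stereocenter to relay or protect its configuration. The fragile groups are the O1–C2 bond (retro-oxa-Michael opening to the 2′-hydroxychalcone under base, ionisation under acid because ring B is ortho/para-dioxygenated, both of which racemise C2), the prenyl olefin next to a free phenol (acid-induced chroman formation) and the electron-rich styrenic olefin of ring D (acid, oxidants, hydrogenation). The real difficulty is therefore not the carbon skeleton but fixing this single, labile stereocenter of ring C under conditions mild enough for two olefins and two phenols, together with the regiochemistry of the two C5 units (prenyl between two oxygens on ring A, linear rather than angular pyran fusion on ring B). The key step exploits the constitutional relationship between ring C (O1–C2–C3–C4=O) and an isomeric 1,3-dioxine ring in which C2 is an acetal carbon bound to O1 and to the oxygen that becomes the C4 carbonyl oxygen, with C3 as an exocyclic methylidene on C4. A 1,3 shift of C2 from that oxygen to C3 turns the acetal into the pyranone, and the cation-stabilising power of ring B at C2, the very feature that makes the target labile, supplies the driving force for ionisation.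

## Logic of the disconnections

**21 to 20.** Cut: the two O–Si bonds (at the C7 and C2′ oxygens). Reason: both phenols must be masked through an organotitanium reagent, a silyl triflate and a cationic rearrangement, and a free C2′ hydroxyl next to the ionising carbon would divert the cation to an ortho-quinone methide. Gain: none in skeleton; 20 already holds the full framework and the stereocenter. Demand: cleavage without base, because phenoxide formation opens ring C of 21 and racemises C2.

**20 to 18 (through 19).** Cut: the C2–C3 bond of ring C, with C2 reconnected to the C4 carbonyl oxygen; forwards this is a 1,3-O-to-C shift. In one sentence: the flavanone is made by a chiral-acid-catalysed Petasis–Ferrier-type rearrangement of the racemic cyclic vinyl acetal 18. Reason: the cut removes the stereocenter, the ketone and ring C at once and replaces the one ring C–C bond by two C–O bonds of an acetal. Gain: the stereocenter becomes an acetal carbon whose configuration is irrelevant, and the precursor is reachable from a salicylic acid and an aldehyde. Demand: face-selective recombination inside a chiral ion pair, attack by the enol in preference to the prenyl and ring D olefins, and strict exclusion of water.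

**18 to 17.** Cut: the exocyclic C4=CH2 bond, back to the C4=O of a lactone. Reason: C3 then comes from a one-carbon reagent and the ring is a simple acylal. Gain: 17 is an ester-acetal of two stable halves. Demand: a methylenation that is neither acidic nor basic, so that the acylal, the silyl ethers and both olefins survive.

**17 to 15 + 7.** Cut: both C–O bonds at the acetal carbon (C2–O1 and C2–O3). Reason: this splits the molecule into ring A and ring B halves of similar size, and acetal formation needs no stereocontrol. Gain: full convergence; each half is a substituted benzene derivative. Demand: acetalisation at low temperature under conditions tolerated by prenyl, chromene and aryl silyl ether; only the salicylic oxygen pair of 15 may react, hence the silyl ether on its C4 oxygen.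

**15 to 13 to 12.** Cut: the C4–O–Si bond, then the ester O–CH3 bond (functional group changes only). Reason: the acid is needed for the acetal, the silyl ether for the later steps. Gain: 12 is a simple ester. Demand: hydrolysis must precede silylation, because an aryl silyl ether would not survive saponification; the silyl ester formed alongside must be cleaved selectively, and the acid must be liberated cold to avoid decarboxylation.

**12 to 11 to 10 to 8 + 9.** Cut: the C3–CH2 bond of the prenyl group, traced back through a [3,3] shift to the O–C bond of a tertiary allyl ether on the C4 oxygen, then to the corresponding alkyne, then to the O–C(tertiary) bond. Reason: direct C-prenylation of 8 is unselective, whereas delivery from the C4 oxygen can reach only C3 or C5, and the hydrogen-bonded chelate of the C2 hydroxyl with the ester biases it to C3. Gain: 8 and 9 are commercial. Demand: monoalkylation at the C4 hydroxyl, a semihydrogenation that stops at the alkene, and a rearrangement temperature low enough to avoid loss of the allyl group.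

**7 to 6 to 5.** Cut: the O–Si bond, then the C6–CHO bond. Reason: the formyl carbon becomes C2 of the target, and the phenol of 5 directs its introduction. Gain: 5 is a small bicyclic phenol. Demand: formylation at C6 rather than C8 under non-acidic conditions.

**5 to 3 to 1 + 2.** Cut: the C3=C4 olefin of ring D back to a C4 ketone (reduction and dehydration), then the aryl–acyl bond and the ring O–C bond of the chromanone. Reason: acylation followed by oxa-Michael closure gives the linear fusion unambiguously, whereas direct chromene annulation of 1 with an enal gives mixtures of positional isomers. Gain: 1 and 2 are commercial. Demand: dehydration without acid-induced dimerisation of 5.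

## Other disconnections considered

**Alternative 1:** Cut of the O1–C2 bond (and, one step earlier, the C2=C3 bond by aldol condensation). Forward key step: asymmetric intramolecular oxa-Michael addition of the ring A hydroxyl of 2′-hydroxychalcone A1, the Claisen–Schmidt product derived from 7. This is the route that comes to mind first. It is not preferred for these reasons:
- The oxa-Michael addition is reversible under every basic or bifunctional catalyst that promotes it, and the same retro-reaction racemises the product, so the enantiomeric purity is limited by an equilibrium. For chalcones without an extra activating ester the known catalysts are only moderately selective.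
- The β-carbon of A1 is deactivated by the ortho/para-dioxygenated ring B.
- The strongly basic condensation does not tolerate aryl silyl ethers and would force acetal-type protection, whose acidic removal endangers the prenyl and chromene groups.
- The chosen plan forms the stereocenter in an irreversible C–C bond formation and turns the donor character of ring B into an advantage.

**Alternative 2:** Cut of the C2–C1′ bond. Forward key step: enantioselective conjugate addition of arylboronic acid A3 to chromone A2, catalysed by Pd(OCOCF3)2 with a chiral pyridine-oxazoline or by [RhCl(C2H4)2]2 with a chiral diene. It is not preferred for these reasons: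
- A3 is electron-rich and ortho-oxygenated, the class of boronic acid most prone to protodeboronation and slowest in the insertion step.
- Cationic divalent palladium can also engage the prenyl and chromene olefins.
- A2 and A3 each need their own multistep preparation (A3 by regioselective halogenation and metalation of the chromene nucleus), so the sequence is longer than the acid-plus-aldehyde assembly of the chosen plan.

**Alternative 3:** Cut of the C2–H and C3–H bonds, that is, dearomatising asymmetric 1,4-reduction of the flat flavone A4 with CuH generated from Cu(OAc)2, a chiral bisphosphine and a hydrosilane, or asymmetric hydrogenation. It is not preferred for these reasons: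
- A4 is a vinylogous ester with a twisted, ortho-substituted 2-aryl group and thus a poor hydride acceptor.
- Hydrogenation catalysts able to reduce flavones would also saturate the prenyl and ring D olefins and tend to over-reduce the ketone.
- A4 is reached only by a redox detour (condensation, oxidation to the pyranone, then reduction), which is longer than the chosen plan.

Key step: step 12

## Route

Step 1
Reactants: 1 resorcinol (benzene-1,3-diol); 2 3-methylbut-2-enoic acid
Product: 3 7-hydroxy-2,2-dimethyl-2,3-dihydro-4H-chromen-4-one
Conditions: P2O5/MeSO3H (1:10 w/w), 70 °C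
Reagents that add atoms: none
Why: Friedel–Crafts acylation of the resorcinol ring para to one hydroxyl, followed in the same medium by oxa-Michael closure of the ortho hydroxyl onto the β,β-dimethyl enone; because the new C–C bond is para to the surviving hydroxyl, the later pyran fusion can only be linear. No stereocenter is formed.

Step 2
Reactants: 3 7-hydroxy-2,2-dimethyl-2,3-dihydro-4H-chromen-4-one
Product: 5 2,2-dimethyl-2H-chromen-7-ol, via 2,2-dimethylchromane-4,7-diol 4 (not isolated)
Conditions: NaBH4, MeOH/THF, 0 °C to rt; aqueous NH4Cl work-up; crude 4, p-TsOH·H2O (2 mol %), toluene, 60 °C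
Reagents that add atoms: none
Why: Borohydride reduction of the aryl ketone and acid-catalysed E1 dehydration of benzylic alcohol 4, whose cation is stabilised by the para hydroxyl and the ortho ring oxygen; the stereocenter of racemic 4 is destroyed again in the same operation.

Step 3
Reactants: 5 2,2-dimethyl-2H-chromen-7-ol
Product: 6 7-hydroxy-2,2-dimethyl-2H-chromene-6-carbaldehyde
Conditions: MgCl2, Et3N, (CH2O)n, MeCN, reflux
Reagents that add atoms: paraformaldehyde (formaldehyde source), C=O
Why: Magnesium phenoxide-directed ortho-formylation (Casnati–Skattebøl reaction); of the two positions ortho to the hydroxyl, C6 (para to the ring oxygen, unhindered) should be taken in preference to C8 (flanked by two oxygens), as is usual for 3-alkoxyphenols, and the non-acidic medium spares the chromene olefin.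

Step 4
Reactants: 6 7-hydroxy-2,2-dimethyl-2H-chromene-6-carbaldehyde
Product: 7 7-[(tert-butyldimethylsilyl)oxy]-2,2-dimethyl-2H-chromene-6-carbaldehyde
Conditions: t-BuMe2SiCl, imidazole, DMF, rt
Reagents that add atoms: tert-butyldimethylsilyl chloride, CC(C)(C)[Si](C)(C)Cl
Why: Standard silylation of the chelated phenol; the silyl ether masks the phenol against the titanium reagent of step 11 and prevents ortho-quinone methide formation when the neighbouring carbon is ionised in step 12.

Step 5
Reactants: 8 methyl 2,4-dihydroxybenzoate; 9 3-chloro-3-methylbut-1-yne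
Product: 10 methyl 2-hydroxy-4-[(2-methylbut-3-yn-2-yl)oxy]benzoate
Conditions: K2CO3, KI (cat.), CuI (cat.), acetone, reflux
Reagents that add atoms: none
Why: Copper-assisted O-alkylation of a phenoxide with a tertiary propargylic chloride; the C4 hydroxyl is the more acidic and is not tied up in the hydrogen bond to the ester carbonyl, so it should react selectively.

Step 6
Reactants: 10 methyl 2-hydroxy-4-[(2-methylbut-3-yn-2-yl)oxy]benzoate
Product: 11 methyl 2-hydroxy-4-[(2-methylbut-3-en-2-yl)oxy]benzoate
Conditions: H2 (1 atm), Pd/CaCO3 poisoned with Pb(OAc)2, quinoline, EtOAc, rt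
Reagents that add atoms: none
Why: Semihydrogenation of the terminal alkyne on poisoned palladium stops at the alkene; the aryl ether and the ester are inert.

Step 7
Reactants: 11 methyl 2-hydroxy-4-[(2-methylbut-3-en-2-yl)oxy]benzoate
Product: 12 methyl 2,4-dihydroxy-3-(3-methylbut-2-en-1-yl)benzoate
Conditions: N,N-diethylaniline, 130 °C
Reagents that add atoms: none
Why: Aromatic Claisen rearrangement ([3,3]-sigmatropic shift) followed by tautomerisation; the tertiary allyl ether inverts to deliver a prenyl group, and the hydrogen-bonded chelate between the C2 hydroxyl and the ester localises double-bond character in the C3–C4 bond, which should direct migration to C3 rather than C5.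

Step 8
Reactants: 12 methyl 2,4-dihydroxy-3-(3-methylbut-2-en-1-yl)benzoate
Product: 13 2,4-dihydroxy-3-(3-methylbut-2-en-1-yl)benzoic acid
Conditions: LiOH·H2O, THF/MeOH/H2O, 50 °C; then 1 M HCl, 0 °C
Reagents that add atoms: lithium hydroxide, [Li+].[OH-]
Why: Saponification of the methyl ester as its phenoxide; acidification in the cold avoids the thermal decarboxylation to which 2,4-dihydroxybenzoic acids are prone, and the prenyl group is inert to base.

Step 9
Reactants: 13 2,4-dihydroxy-3-(3-methylbut-2-en-1-yl)benzoic acid
Product: 15 4-[(tert-butyldimethylsilyl)oxy]-2-hydroxy-3-(3-methylbut-2-en-1-yl)benzoic acid, via the bis-silylated silyl ester 14 (not isolated)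
Conditions: t-BuMe2SiCl (2.3 equiv), imidazole, DMF, 0 °C to rt; then AcOH/THF/H2O, rt
Reagents that add atoms: tert-butyldimethylsilyl chloride, CC(C)(C)[Si](C)(C)Cl
Why: Silylation of the carboxyl and of the unhindered C4 hydroxyl (the C2 hydroxyl is hydrogen-bonded and flanked on both sides); silyl ester 14 is far more labile than the aryl silyl ether and is hydrolysed selectively by aqueous acetic acid. This order is used because an aryl silyl ether would not survive step 8.

Step 10
Reactants: 15 4-[(tert-butyldimethylsilyl)oxy]-2-hydroxy-3-(3-methylbut-2-en-1-yl)benzoic acid; 7 7-[(tert-butyldimethylsilyl)oxy]-2,2-dimethyl-2H-chromene-6-carbaldehyde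
Product: 17 rac-7-[(tert-butyldimethylsilyl)oxy]-2-{7-[(tert-butyldimethylsilyl)oxy]-2,2-dimethyl-2H-chromen-6-yl}-8-(3-methylbut-2-en-1-yl)-4H-1,3-benzodioxin-4-one, via bis(trimethylsilyl) derivative 16 (not isolated)
Conditions: (Me3Si)2NH, Me3SiCl (cat.), CH2Cl2, 40 °C, then evaporation; 7, Me3SiOTf (5 mol %), CH2Cl2, −78 °C; pyridine quench
Reagents that add atoms: hexamethyldisilazane, C[Si](C)(C)N[Si](C)(C)C (its trimethylsilyl groups are present in 16 only)
Why: Silyl triflate-catalysed acetalisation of an aldehyde with a bis-silylated hydroxy acid, the standard entry to the 1,3-dioxan-4-ones of Petasis–Ferrier sequences, applied here to a salicylic acid: silyloxocarbenium formation from 7, attack by the phenolic oxygen, and ring closure by the silyl ester oxygen with loss of hexamethyldisiloxane. The acetal carbon is formed racemic, which is of no consequence because it is ionised in step 12.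

Step 11
Reactants: 17 rac-7-[(tert-butyldimethylsilyl)oxy]-2-{7-[(tert-butyldimethylsilyl)oxy]-2,2-dimethyl-2H-chromen-6-yl}-8-(3-methylbut-2-en-1-yl)-4H-1,3-benzodioxin-4-one
Product: 18 rac-7-[(tert-butyldimethylsilyl)oxy]-2-{7-[(tert-butyldimethylsilyl)oxy]-2,2-dimethyl-2H-chromen-6-yl}-4-methylidene-8-(3-methylbut-2-en-1-yl)-4H-1,3-benzodioxine
Conditions: (C5H5)2Ti(CH3)2 (2.5 equiv), toluene, 65 °C, dark; filtration through basic alumina
Reagents that add atoms: dimethyltitanocene (C5H5)2Ti(CH3)2, C[Ti](C)(C1C=CC=C1)C1C=CC=C1
Why: Carbonyl methylenation of a lactone by titanocene methylidene generated thermally from (C5H5)2Ti(CH3)2, via an oxatitanacyclobutane; the reagent is neither acidic nor basic, so the acylal, the silyl ethers and both olefins should survive, and it is the standard way to the vinyl acetals used in Petasis–Ferrier rearrangements.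

Step 12
Reactants: 18 rac-7-[(tert-butyldimethylsilyl)oxy]-2-{7-[(tert-butyldimethylsilyl)oxy]-2,2-dimethyl-2H-chromen-6-yl}-4-methylidene-8-(3-methylbut-2-en-1-yl)-4H-1,3-benzodioxine
Product: 20 (2S)-7-[(tert-butyldimethylsilyl)oxy]-2-{7-[(tert-butyldimethylsilyl)oxy]-2,2-dimethyl-2H-chromen-6-yl}-8-(3-methylbut-2-en-1-yl)-2,3-dihydro-4H-chromen-4-one, via oxocarbenium enol ion pair 19 (not isolated)
Conditions: 3,3'-bis(2,4,6-triisopropylphenyl)-1,1'-binaphthyl-2,2'-diyl hydrogen phosphate (5 mol %, antipode chosen for the 2S ketone), 5 Å molecular sieves, toluene, −40 °C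
Reagents that add atoms: none
Why: Proposed new method: a catalytic enantioselective 1,3-O-to-C (Petasis–Ferrier-type) rearrangement of a benzo-fused vinyl acetal, whose closest known relatives are the rearrangement of 4-methylidene-1,3-dioxanes to tetrahydropyran-4-ones promoted by Me2AlCl or i-Bu3Al and the chiral phosphoric acid-catalysed aza-Petasis–Ferrier rearrangement of hemiaminal vinyl ethers. The acid hydrogen-bonds to the enol-ether oxygen O3 of 18 and assists heterolysis of the C2–O3 bond, which is unusually easy because the cationic carbon is stabilised by O1 and by the ortho-silyloxy/para-alkoxy ring B; this gives ion pair 19, an O-aryl oxocarbenium ion tethered through ring A to the enol of the ring A methyl ketone, with the chiral phosphate held against the cation and accepting a hydrogen bond from the enol hydroxyl. Before the enol carbon can reach C2 the enol must turn about the C4–C4a bond by roughly half a turn, and in that time the cation relaxes through its planar conjugated conformer, so the configuration of the acetal carbon of racemic 18 is erased and both enantiomers converge on the same ion pair. Ring C then closes by C3–C2 bond formation in a 6-(enolendo)-endo-trig, aldol-type attack of the enol on the oxocarbenium carbon, and transfer of the enol proton to the phosphate releases ketone 20 and the catalyst. The only new stereocenter, C2, is set here by the chiral counter-anion, which differentiates the two faces of the oxocarbenium ion in a compact, doubly bound transition state in a non-polar solvent at low temperature. The step needs attack through carbon rather than return through oxygen (return only regenerates 18 and is no loss), attack by the enol rather than by the C8 prenyl olefin or the ring D olefin (expected from the far higher nucleophilicity of the phosphate-bound enol and from the reversibility of any Prins-type addition to so stabilised a cation), and exclusion of water (molecular sieves), since hydrolysis would return the methyl ketone and 7. The C–C bond formation is irreversible, and the weak acid and low temperature are chosen so that 20 does not re-ionise at C2–O1.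

Step 13
Reactants: 20 (2S)-7-[(tert-butyldimethylsilyl)oxy]-2-{7-[(tert-butyldimethylsilyl)oxy]-2,2-dimethyl-2H-chromen-6-yl}-8-(3-methylbut-2-en-1-yl)-2,3-dihydro-4H-chromen-4-one
Product: 21 (2S)-7-hydroxy-2-(7-hydroxy-2,2-dimethyl-2H-chromen-6-yl)-8-(3-methylbut-2-en-1-yl)-2,3-dihydro-4H-chromen-4-one
Conditions: HF·pyridine, pyridine, THF, 0 °C to rt
Reagents that add atoms: none
Why: Fluoride-induced cleavage of both aryl silyl ethers in a buffered, weakly acidic medium; no phenoxide is generated, so the retro-oxa-Michael opening that would racemise C2 is avoided, and the medium is too weakly acidic to ionise C2–O1 or to cyclise the prenyl group onto the C7 hydroxyl.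

## Compound list

1 | resorcinol (benzene-1,3-diol) | Oc1cccc(O)c1 | starting material
2 | 3-methylbut-2-enoic acid | CC(C)=CC(=O)O | starting material
3 | 7-hydroxy-2,2-dimethyl-2,3-dihydro-4H-chromen-4-one | CC1(C)CC(=O)c2ccc(O)cc2O1 | intermediate
4 | 2,2-dimethylchromane-4,7-diol (racemic, not isolated) | CC1(C)CC(O)c2ccc(O)cc2O1 | intermediate
5 | 2,2-dimethyl-2H-chromen-7-ol | CC1(C)C=Cc2ccc(O)cc2O1 | intermediate
6 | 7-hydroxy-2,2-dimethyl-2H-chromene-6-carbaldehyde | CC1(C)C=Cc2cc(C=O)c(O)cc2O1 | intermediate
7 | 7-[(tert-butyldimethylsilyl)oxy]-2,2-dimethyl-2H-chromene-6-carbaldehyde | CC1(C)C=Cc2cc(C=O)c(O[Si](C)(C)C(C)(C)C)cc2O1 | intermediate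
8 | methyl 2,4-dihydroxybenzoate | COC(=O)c1ccc(O)cc1O | starting material
9 | 3-chloro-3-methylbut-1-yne | CC(C)(Cl)C#C | starting material
10 | methyl 2-hydroxy-4-[(2-methylbut-3-yn-2-yl)oxy]benzoate | COC(=O)c1ccc(OC(C)(C)C#C)cc1O | intermediate
11 | methyl 2-hydroxy-4-[(2-methylbut-3-en-2-yl)oxy]benzoate | COC(=O)c1ccc(OC(C)(C)C=C)cc1O | intermediate
12 | methyl 2,4-dihydroxy-3-(3-methylbut-2-en-1-yl)benzoate | COC(=O)c1ccc(O)c(CC=C(C)C)c1O | intermediate
13 | 2,4-dihydroxy-3-(3-methylbut-2-en-1-yl)benzoic acid | OC(=O)c1ccc(O)c(CC=C(C)C)c1O | intermediate
14 | tert-butyldimethylsilyl 4-[(tert-butyldimethylsilyl)oxy]-2-hydroxy-3-(3-methylbut-2-en-1-yl)benzoate (not isolated) | CC(C)=CCc1c(O[Si](C)(C)C(C)(C)C)ccc(C(=O)O[Si](C)(C)C(C)(C)C)c1O | intermediate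
15 | 4-[(tert-butyldimethylsilyl)oxy]-2-hydroxy-3-(3-methylbut-2-en-1-yl)benzoic acid | CC(C)=CCc1c(O[Si](C)(C)C(C)(C)C)ccc(C(=O)O)c1O | intermediate
16 | trimethylsilyl 4-[(tert-butyldimethylsilyl)oxy]-3-(3-methylbut-2-en-1-yl)-2-[(trimethylsilyl)oxy]benzoate (not isolated) | CC(C)=CCc1c(O[Si](C)(C)C(C)(C)C)ccc(C(=O)O[Si](C)(C)C)c1O[Si](C)(C)C | intermediate
17 | rac-7-[(tert-butyldimethylsilyl)oxy]-2-{7-[(tert-butyldimethylsilyl)oxy]-2,2-dimethyl-2H-chromen-6-yl}-8-(3-methylbut-2-en-1-yl)-4H-1,3-benzodioxin-4-one | CC(C)=CCc1c(O[Si](C)(C)C(C)(C)C)ccc2c1OC(c1cc3c(cc1O[Si](C)(C)C(C)(C)C)OC(C)(C)C=C3)OC2=O | intermediate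
18 | rac-7-[(tert-butyldimethylsilyl)oxy]-2-{7-[(tert-butyldimethylsilyl)oxy]-2,2-dimethyl-2H-chromen-6-yl}-4-methylidene-8-(3-methylbut-2-en-1-yl)-4H-1,3-benzodioxine | C=C1OC(c2cc3c(cc2O[Si](C)(C)C(C)(C)C)OC(C)(C)C=C3)Oc2c1ccc(O[Si](C)(C)C(C)(C)C)c2CC=C(C)C | intermediate
19 | oxocarbenium enol ion pair: O-aryl oxocarbenium ion carrying the ring A enol, paired with the catalyst phosphate (cation shown, not isolated) | C=C(O)c1ccc(O[Si](C)(C)C(C)(C)C)c(CC=C(C)C)c1[O+]=Cc1cc2c(cc1O[Si](C)(C)C(C)(C)C)OC(C)(C)C=C2 | intermediate
20 | (2S)-7-[(tert-butyldimethylsilyl)oxy]-2-{7-[(tert-butyldimethylsilyl)oxy]-2,2-dimethyl-2H-chromen-6-yl}-8-(3-methylbut-2-en-1-yl)-2,3-dihydro-4H-chromen-4-one | CC(C)=CCc1c(O[Si](C)(C)C(C)(C)C)ccc2c1O[C@H](c1cc3c(cc1O[Si](C)(C)C(C)(C)C)OC(C)(C)C=C3)CC2=O | intermediate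
21 | (2S)-7-hydroxy-2-(7-hydroxy-2,2-dimethyl-2H-chromen-6-yl)-8-(3-methylbut-2-en-1-yl)-2,3-dihydro-4H-chromen-4-one | CC(C)=CCc1c(O)ccc2c1O[C@H](c1cc3c(cc1O)OC(C)(C)C=C3)CC2=O | target

## Step count and least certain steps

Total step count: 13 (steps 1–4 for the ring B aldehyde, steps 5–9 for the ring A acid, steps 10–13 after their union). Longest linear sequence: 9 steps (steps 5 to 13, from 8 and 9).

**Step 12 (key step, proposed new method).** The most likely failures are insufficient facial discrimination in the ion-pair recombination (a loosely bound ion pair or a trace-acid background reaction), protonation of the enol ether at carbon leading to hydrolysis in place of ionisation, and slow re-ionisation of the product at C2–O1 that erodes the enantiomeric purity. The fallback uses known chemistry and sets the stereocenter by a catalytic asymmetric oxa-Michael addition to an activated alkylidene β-keto ester. It sets out from 15 (with 7) and comes back to the route at 20. Acid 15 is activated with 1,1'-carbonyldiimidazole and condensed with magnesium bis(mono-tert-butyl malonate), Mg(O2CCH2CO2t-Bu)2, to give the β-keto ester tert-butyl 3-{4-[(tert-butyldimethylsilyl)oxy]-2-hydroxy-3-(3-methylbut-2-en-1-yl)phenyl}-3-oxopropanoate F1. Knoevenagel condensation of F1 with 7 (piperidine, AcOH, molecular sieves, toluene) should give the alkylidene β-keto ester tert-butyl 2-{4-[(tert-butyldimethylsilyl)oxy]-2-hydroxy-3-(3-methylbut-2-en-1-yl)benzoyl}-3-{7-[(tert-butyldimethylsilyl)oxy]-2,2-dimethyl-2H-chromen-6-yl}prop-2-enoate F2. A cinchona alkaloid-derived bifunctional thiourea (quinine or quinidine series, chosen for the 2S sense) then promotes enantioselective oxa-Michael ring closure to tert-butyl (2S)-7-[(tert-butyldimethylsilyl)oxy]-2-{7-[(tert-butyldimethylsilyl)oxy]-2,2-dimethyl-2H-chromen-6-yl}-8-(3-methylbut-2-en-1-yl)-4-oxochromane-3-carboxylate F3. Acid-induced loss of isobutene with decarboxylation (p-TsOH, toluene, the lowest workable temperature) should lead to 20.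

**Step 10.** The most likely failures are Prins-type capture of the transient oxocarbenium ion by the neighbouring prenyl olefin of 16 or by the chromene olefin of 7, loss of the ortho silyl ether of 7 under the silyl triflate, and an unfavourable equilibrium for so electron-rich and hindered an aldehyde. The fallback replaces carbonyl condensation by acetal exchange from a pre-formed acetal. It sets out from 7 and comes back at 17. Aldehyde 7 is converted with trimethyl orthoformate and pyridinium p-toluenesulfonate into the dimethyl acetal 7-[(tert-butyldimethylsilyl)oxy]-6-(dimethoxymethyl)-2,2-dimethyl-2H-chromene F4, and F4 is exchanged with free acid 15 under pyridinium p-toluenesulfonate catalysis in benzene with continuous removal of methanol on molecular sieves. Ring closure is then driven thermodynamically, without a silyl triflate and without silylation of 15.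

**Step 11.** The most likely failures are ionisation or ring opening of the labile acylal by Lewis-acidic titanium species, and hydrolysis of the vinyl acetal during isolation. The fallback abandons carbonyl olefination: C3 is brought in as the methyl group of a ketone, and the stereocenter is secured by kinetic resolution, a known operation on flavanones. It sets out from 15 (with 7) and comes back at 20. Acid 15 is treated with excess MeLi (THF, −78 to 0 °C) to give the methyl ketone 1-{4-[(tert-butyldimethylsilyl)oxy]-2-hydroxy-3-(3-methylbut-2-en-1-yl)phenyl}ethan-1-one F5. Pyrrolidine-mediated aldol condensation of F5 with 7 and in situ oxa-Michael closure should give the racemic flavanone rac-7-[(tert-butyldimethylsilyl)oxy]-2-{7-[(tert-butyldimethylsilyl)oxy]-2,2-dimethyl-2H-chromen-6-yl}-8-(3-methylbut-2-en-1-yl)-2,3-dihydro-4H-chromen-4-one F6. Asymmetric transfer hydrogenation of F6 with RuCl(p-cymene)[TsDPEN] (antipode chosen so that the 2R ketone is reduced faster) and HCO2H/Et3N, stopped near half conversion, should convert the unwanted enantiomer into the cis alcohol (2R,4R)-7-[(tert-butyldimethylsilyl)oxy]-2-{7-[(tert-butyldimethylsilyl)oxy]-2,2-dimethyl-2H-chromen-6-yl}-8-(3-methylbut-2-en-1-yl)chroman-4-ol F7. The unreduced 2S ketone, which is 20, is separated by chromatography.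

**Step 7.** The most likely failures are competing migration of the allyl group to C5 and thermal loss of the tertiary allyl group as isoprene before it rearranges. The fallback makes the prenyl–arene bond by directed ortho-metalation and the carboxyl carbon by Kolbe–Schmitt carboxylation. It sets out from 1 and comes back at 13. Resorcinol 1 is converted with chloromethyl methyl ether and i-Pr2NEt into 1,3-bis(methoxymethoxy)benzene F8. Lithiation with n-BuLi (THF, 0 °C) at the carbon between the two acetal oxygens, followed by CuI (cat.) and 1-bromo-3-methylbut-2-ene, gives 1,3-bis(methoxymethoxy)-2-(3-methylbut-2-en-1-yl)benzene F9. Brief treatment with dilute HCl in MeOH at rt liberates 2-(3-methylbut-2-en-1-yl)benzene-1,3-diol F10. Carboxylation of F10 with KHCO3 under CO2 with heating, then cold acidification, should give 13, in which the carboxyl can only enter ortho to a hydroxyl and next to the prenyl-bearing carbon's neighbour, the two such positions being equivalent.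

## Further compounds

F1 | step 12 | tert-butyl 3-{4-[(tert-butyldimethylsilyl)oxy]-2-hydroxy-3-(3-methylbut-2-en-1-yl)phenyl}-3-oxopropanoate | CC(C)=CCc1c(O[Si](C)(C)C(C)(C)C)ccc(C(=O)CC(=O)OC(C)(C)C)c1O
F2 | step 12 | tert-butyl 2-{4-[(tert-butyldimethylsilyl)oxy]-2-hydroxy-3-(3-methylbut-2-en-1-yl)benzoyl}-3-{7-[(tert-butyldimethylsilyl)oxy]-2,2-dimethyl-2H-chromen-6-yl}prop-2-enoate (mixture of olefin isomers) | CC(C)=CCc1c(O[Si](C)(C)C(C)(C)C)ccc(C(=O)C(=Cc2cc3C=CC(C)(C)Oc3cc2O[Si](C)(C)C(C)(C)C)C(=O)OC(C)(C)C)c1O
F3 | step 12 | tert-butyl (2S)-7-[(tert-butyldimethylsilyl)oxy]-2-{7-[(tert-butyldimethylsilyl)oxy]-2,2-dimethyl-2H-chromen-6-yl}-8-(3-methylbut-2-en-1-yl)-4-oxochromane-3-carboxylate (C3 epimers and enol) | CC(C)=CCc1c(O[Si](C)(C)C(C)(C)C)ccc2c1O[C@H](c1cc3c(cc1O[Si](C)(C)C(C)(C)C)OC(C)(C)C=C3)C(C(=O)OC(C)(C)C)C2=O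
F4 | step 10 | 7-[(tert-butyldimethylsilyl)oxy]-6-(dimethoxymethyl)-2,2-dimethyl-2H-chromene | COC(OC)c1cc2C=CC(C)(C)Oc2cc1O[Si](C)(C)C(C)(C)C
F5 | step 11 | 1-{4-[(tert-butyldimethylsilyl)oxy]-2-hydroxy-3-(3-methylbut-2-en-1-yl)phenyl}ethan-1-one | CC(=O)c1ccc(O[Si](C)(C)C(C)(C)C)c(CC=C(C)C)c1O
F6 | step 11 | rac-7-[(tert-butyldimethylsilyl)oxy]-2-{7-[(tert-butyldimethylsilyl)oxy]-2,2-dimethyl-2H-chromen-6-yl}-8-(3-methylbut-2-en-1-yl)-2,3-dihydro-4H-chromen-4-one | CC(C)=CCc1c(O[Si](C)(C)C(C)(C)C)ccc2c1OC(c1cc3c(cc1O[Si](C)(C)C(C)(C)C)OC(C)(C)C=C3)CC2=O
F7 | step 11 | (2R,4R)-7-[(tert-butyldimethylsilyl)oxy]-2-{7-[(tert-butyldimethylsilyl)oxy]-2,2-dimethyl-2H-chromen-6-yl}-8-(3-methylbut-2-en-1-yl)chroman-4-ol | CC(C)=CCc1c(O[Si](C)(C)C(C)(C)C)ccc2c1O[C@@H](c1cc3c(cc1O[Si](C)(C)C(C)(C)C)OC(C)(C)C=C3)C[C@H]2O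
F8 | step 7 | 1,3-bis(methoxymethoxy)benzene | COCOc1cccc(OCOC)c1
F9 | step 7 | 1,3-bis(methoxymethoxy)-2-(3-methylbut-2-en-1-yl)benzene | COCOc1cccc(OCOC)c1CC=C(C)C
F10 | step 7 | 2-(3-methylbut-2-en-1-yl)benzene-1,3-diol | CC(C)=CCc1c(O)cccc1O
A1 | alternative 1 | (E)-1-{4-[(tert-butyldimethylsilyl)oxy]-2-hydroxy-3-(3-methylbut-2-en-1-yl)phenyl}-3-{7-[(tert-butyldimethylsilyl)oxy]-2,2-dimethyl-2H-chromen-6-yl}prop-2-en-1-one | CC(C)=CCc1c(O[Si](C)(C)C(C)(C)C)ccc(C(=O)/C=C/c2cc3C=CC(C)(C)Oc3cc2O[Si](C)(C)C(C)(C)C)c1O
A2 | alternative 2 | 7-[(tert-butyldimethylsilyl)oxy]-8-(3-methylbut-2-en-1-yl)-4H-chromen-4-one | CC(C)=CCc1c(O[Si](C)(C)C(C)(C)C)ccc2c1OC=CC2=O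
A3 | alternative 2 | {7-[(tert-butyldimethylsilyl)oxy]-2,2-dimethyl-2H-chromen-6-yl}boronic acid | CC1(C)C=Cc2cc(B(O)O)c(O[Si](C)(C)C(C)(C)C)cc2O1
A4 | alternative 3 | 7-[(tert-butyldimethylsilyl)oxy]-2-{7-[(tert-butyldimethylsilyl)oxy]-2,2-dimethyl-2H-chromen-6-yl}-8-(3-methylbut-2-en-1-yl)-4H-chromen-4-one | CC(C)=CCc1c(O[Si](C)(C)C(C)(C)C)ccc2c1OC(c1cc3c(cc1O[Si](C)(C)C(C)(C)C)OC(C)(C)C=C3)=CC2=O
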